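**Retrosynthetic overview**

- Atoms are numbered C1 (lactone C=O), C5 (ring O–CH), C6 (carbinol), C7–C8–C9 (cyclopropane), C10 (ketone), C11 (acyloxy CH), C12 (CH3). The plan rests on the trans-cyclopropane C7–C8–C9: C9 is α to the C10 ketone and C7 carries the C6 carbinol, so cutting C7–C9 gives a C9 enolate and a cis-C6–C7 epoxide, the γ,δ-epoxy ketone 14.
- 14 comes from the (S)-lactate Weinreb amide 3 and butenyl Grignard 4 (C9–C10), Z-selective cross-metathesis (C6=C7), Sharpless epoxidation (C6, C7), oxidation, asymmetric allylboration (C4–C5 and the C5 centre) and PMB protection.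
- Ring order: the cyclopropane first (step 9, 3-exo-tet), then the 5,6-dihydropyran-2-one by C5 acrylate formation and ring-closing metathesis (C2=C3, step 13).
- End: the C11 silyl ether is exchanged for the O-silyl p-coumarate and both TBS groups are removed.

Key step: step 9

Assumption: (+)-Ipc2BOMe (the reagent made from (−)-α-pinene), the ruthenium dithiolate metathesis catalyst of step 4 and 2-(4-methoxybenzyloxy)-4-methylquinoline are bought; the locants C1–C12 above are used in all steps.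

**Route**

Step 1
Reactants: 1 ethyl (S)-lactate
Product: 2 (S)-2-hydroxy-N-methoxy-N-methylpropanamide
Conditions: MeNH(OMe)·HCl, iPrMgCl, THF, −20 → 0 °C
Reagents that add atoms: N,O-dimethylhydroxylamine hydrochloride, CNOC.Cl
Why: Weinreb amide formation by acyl substitution of the ester with the chloromagnesium amide, the magnesium alkoxide of the lactate hydroxyl keeping C11 from enolising so that the (S) centre is carried over.

Step 2
Reactants: 2 (S)-2-hydroxy-N-methoxy-N-methylpropanamide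
Product: 3 (S)-N-methoxy-N-methyl-2-(triethylsilyloxy)propanamide
Conditions: TESCl, imidazole, DMF, 0 °C → rt
Reagents that add atoms: chlorotriethylsilane, CC[Si](Cl)(CC)CC
Why: Standard silylation of a secondary alcohol, giving a C11 ether that later steers enolisation to C9 and can be removed in the presence of TBS ethers.

Step 3
Reactants: 3 (S)-N-methoxy-N-methyl-2-(triethylsilyloxy)propanamide; 4 but-3-enylmagnesium bromide
Product: 5 (S)-2-(triethylsilyloxy)hept-6-en-3-one
Conditions: THF, 0 °C; aq. NH4Cl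
Reagents that add atoms: none
Why: Weinreb ketone synthesis, in which the Grignard reagent adds once and the magnesium chelate holds until work-up, forming C9–C10 without touching the C11 centre.

Step 4
Reactants: 5 (S)-2-(triethylsilyloxy)hept-6-en-3-one; 6 (Z)-but-2-ene-1,4-diol
Product: 7 (S,Z)-8-hydroxy-2-(triethylsilyloxy)oct-6-en-3-one
Conditions: Ru(=CH-C6H4-2-OiPr)(SIMes)(3,6-Cl2C6H2S2) (5 mol%), 6 (2–3 equiv), THF, 22 °C, 100 torr
Reagents that add atoms: none
Why: Z-selective olefin cross-metathesis with a ruthenium dithiolate catalyst, a catalyst class known to pass the cis CH–CH2OH unit of (Z)-but-2-ene-1,4-diol on to terminal alkenes with retention of geometry, the ketone and silyl ether being spectators.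

Step 5
Reactants: 7 (S,Z)-8-hydroxy-2-(triethylsilyloxy)oct-6-en-3-one
Product: 8 (S)-5-[(2S,3R)-3-(hydroxymethyl)oxiran-2-yl]-2-(triethylsilyloxy)pentan-3-one
Conditions: Ti(OiPr)4 (20 mol%), diethyl D-(−)-tartrate (24 mol%), t-BuOOH, 4 Å MS, CH2Cl2, −20 °C
Reagents that add atoms: tert-butyl hydroperoxide, CC(C)(C)OO
Why: Sharpless asymmetric epoxidation of a Z-allylic alcohol, in which the D-(−)-tartrate titanium complex delivers oxygen to the face that gives the (6R,7S) cis-epoxide by syn addition, the minor epoxide being a diastereomer because of C11 and thus removable by chromatography.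

Step 6
Reactants: 8 (S)-5-[(2S,3R)-3-(hydroxymethyl)oxiran-2-yl]-2-(triethylsilyloxy)pentan-3-one
Product: 9 (2S,3S)-3-[(S)-3-oxo-4-(triethylsilyloxy)pentyl]oxirane-2-carbaldehyde
Conditions: Dess–Martin periodinane, NaHCO3, CH2Cl2, 0 °C → rt; used crude
Reagents that add atoms: none
Why: Dess–Martin oxidation of the primary alcohol under buffered, non-enolising conditions should give the cis-epoxy aldehyde without epimerisation at C6 and without acid-induced reaction between ketone and epoxide.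

Step 7
Reactants: 9 (2S,3S)-3-[(S)-3-oxo-4-(triethylsilyloxy)pentyl]oxirane-2-carbaldehyde; 10 allylmagnesium bromide
Product: 13 (S)-5-{(2S,3R)-3-[(R)-1-hydroxybut-3-en-1-yl]oxiran-2-yl}-2-(triethylsilyloxy)pentan-3-one, via (+)-B-allyldiisopinocampheylborane 11 (not isolated), via O-diisopinocampheylboryl adduct 12 (not isolated)
Conditions: (+)-Ipc2BOMe, 10 (0.95 equiv), Et2O, 0 °C → rt; then 9, −78 °C; NaBO3·4H2O, THF/H2O, rt
Reagents that add atoms: none
Why: Brown allylboration through a closed chair transition state, in which the reagent from (−)-α-pinene adds allyl to the Re face of the aldehyde, the same face that the Cornforth/Felkin–Anh arrangement of the cis-epoxy aldehyde prefers (matched case), so that C5 should be set as R (anti to the epoxide oxygen) while the hindered C10 ketone reacts far more slowly at −78 °C.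

Step 8
Reactants: 13 (S)-5-{(2S,3R)-3-[(R)-1-hydroxybut-3-en-1-yl]oxiran-2-yl}-2-(triethylsilyloxy)pentan-3-one
Product: 14 (S)-5-{(2S,3S)-3-[(R)-1-(4-methoxybenzyloxy)but-3-en-1-yl]oxiran-2-yl}-2-(triethylsilyloxy)pentan-3-one
Conditions: 2-(4-methoxybenzyloxy)-4-methylquinoline, MeOTf, MgO, PhCF3, 0 °C → rt
Reagents that add atoms: 2-(4-methoxybenzyloxy)-4-methylquinoline, COc1ccc(COc2cc(C)c3ccccc3n2)cc1
Why: p-Methoxybenzyl transfer from the N-methylquinolinium salt formed in the flask under neutral conditions (MgO takes up acid), chosen because the substrate has an enolisable ketone that rules out NaH and a γ,δ-epoxy ketone that rules out strong acid, and giving an ether that cannot migrate to the C6 alkoxide of step 9.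

Step 9
Reactants: 14 (S)-5-{(2S,3S)-3-[(R)-1-(4-methoxybenzyloxy)but-3-en-1-yl]oxiran-2-yl}-2-(triethylsilyloxy)pentan-3-one
Product: 16 (S)-1-{(1S,2S)-2-[(1S,2R)-1-hydroxy-2-(4-methoxybenzyloxy)pent-4-en-1-yl]cyclopropyl}-2-(triethylsilyloxy)propan-1-one, via lithium (Z)-enolate 15 (not isolated)
Conditions: LiN(SiMe3)2 (1.2 equiv), THF, −78 → 0 °C; aq. NH4Cl
Reagents that add atoms: none
Why: LiN(SiMe3)2 removes a C9 proton kinetically, because α-silyloxy ketones enolise away from the hindered, oxygen-bearing C11, and the enolate carbon then displaces the epoxide oxygen at C7 from the rear side in an intramolecular SN2 reaction. The closest known reaction type is the base-induced cyclisation of γ,δ-epoxy ketones, esters, nitriles and sulfones to 2-(1-hydroxyalkyl)cyclopropyl carbonyl compounds, related to the closure of 5-halo-2-pentanones to cyclopropyl ketones. The cyclopropane closes in the 3-exo-tet mode, which is faster than 4-exo attack at C6 (also deactivated by the C5 ether) and than 5-exo O-alkylation, the lithium ion holding the enolate oxygen. C7 is fixed by inversion of the epoxide carbon, C6 keeps its C–O bond and becomes the (6S) carbinol, and C9 is set by the transition state that places the acyl group trans to the C6 side chain. The step needs C9 over C11 enolisation (secured by the OTES group), C over O alkylation and C7 over C6 attack (secured by ring size and lithium) and trans closure (steric). It is driven by the return of the C=O bond and the lithium alkoxide, the ring strain being about equal on both sides.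

Step 10
Reactants: 16 (S)-1-{(1S,2S)-2-[(1S,2R)-1-hydroxy-2-(4-methoxybenzyloxy)pent-4-en-1-yl]cyclopropyl}-2-(triethylsilyloxy)propan-1-one
Product: 17 (S)-1-{(1S,2S)-2-[(1S,2R)-1-(tert-butyldimethylsilyloxy)-2-(4-methoxybenzyloxy)pent-4-en-1-yl]cyclopropyl}-2-(triethylsilyloxy)propan-1-one
Conditions: TBSOTf, 2,6-lutidine, CH2Cl2, −78 °C
Reagents that add atoms: tert-butyldimethylsilyl triflate, CC(C)(C)[Si](C)(C)OS(=O)(=O)C(F)(F)F
Why: Silylation of the hindered C6 alcohol with a silyl triflate and a hindered base at low temperature, which should leave the PMB and TES ethers and the cyclopropyl ketone untouched and sets C6 apart from C5 for lactone formation.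

Step 11
Reactants: 17 (S)-1-{(1S,2S)-2-[(1S,2R)-1-(tert-butyldimethylsilyloxy)-2-(4-methoxybenzyloxy)pent-4-en-1-yl]cyclopropyl}-2-(triethylsilyloxy)propan-1-one
Product: 18 (S)-1-{(1S,2S)-2-[(1S,2R)-1-(tert-butyldimethylsilyloxy)-2-hydroxypent-4-en-1-yl]cyclopropyl}-2-(triethylsilyloxy)propan-1-one
Conditions: DDQ, CH2Cl2/pH 7 buffer, 0 °C
Reagents that add atoms: none
Why: Oxidative cleavage of the electron-rich PMB ether by DDQ through a benzylic oxocarbenium ion that water hydrolyses, silyl ethers, terminal alkene and cyclopropyl ketone not being oxidised.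

Step 12
Reactants: 18 (S)-1-{(1S,2S)-2-[(1S,2R)-1-(tert-butyldimethylsilyloxy)-2-hydroxypent-4-en-1-yl]cyclopropyl}-2-(triethylsilyloxy)propan-1-one; 19 acryloyl chloride
Product: 20 (1S,2R)-1-(tert-butyldimethylsilyloxy)-1-{(1S,2S)-2-[(S)-2-(triethylsilyloxy)propanoyl]cyclopropyl}pent-4-en-2-yl acrylate
Conditions: iPr2NEt, DMAP (cat.), CH2Cl2, −20 → 0 °C
Reagents that add atoms: none
Why: O-Acylation of the C5 alcohol by the acid chloride with an amine base and nucleophilic catalysis, no stereocentre being touched and C6 being blocked.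

Step 13
Reactants: 20 (1S,2R)-1-(tert-butyldimethylsilyloxy)-1-{(1S,2S)-2-[(S)-2-(triethylsilyloxy)propanoyl]cyclopropyl}pent-4-en-2-yl acrylate
Product: 21 (R)-6-[(S)-(tert-butyldimethylsilyloxy){(1S,2S)-2-[(S)-2-(triethylsilyloxy)propanoyl]cyclopropyl}methyl]-5,6-dihydro-2H-pyran-2-one
Conditions: RuCl2(=CHPh)(SIMes)(PCy3) (second-generation Grubbs catalyst, 5 mol%), CH2Cl2 (2 mM), 40 °C
Reagents that add atoms: none
Why: Ring-closing metathesis between the terminal alkene and the acrylate forms C2=C3 and the six-membered lactone, whose ring size enforces the cis alkene and whose formation is driven by loss of ethene.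

Step 14
Reactants: 21 (R)-6-[(S)-(tert-butyldimethylsilyloxy){(1S,2S)-2-[(S)-2-(triethylsilyloxy)propanoyl]cyclopropyl}methyl]-5,6-dihydro-2H-pyran-2-one
Product: 22 (R)-6-[(S)-(tert-butyldimethylsilyloxy){(1S,2S)-2-[(S)-2-hydroxypropanoyl]cyclopropyl}methyl]-5,6-dihydro-2H-pyran-2-one
Conditions: HF·pyridine, pyridine, THF, 0 °C
Reagents that add atoms: none
Why: Buffered HF·pyridine cleaves the TES ether much faster than the hindered secondary TBS ether, freeing only C11–OH under conditions too mild for enediol epimerisation of the α-hydroxy ketone.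

Step 15
Reactants: 23 p-coumaric acid
Product: 25 (E)-3-[4-(tert-butyldimethylsilyloxy)phenyl]acrylic acid, via tert-butyldimethylsilyl (E)-3-[4-(tert-butyldimethylsilyloxy)phenyl]acrylate 24 (not isolated)
Conditions: TBSCl (2.5 equiv), imidazole, DMF, rt; then AcOH/THF/H2O, rt
Reagents that add atoms: tert-butyldimethylsilyl chloride, CC(C)(C)[Si](C)(C)Cl
Why: Bis-silylation followed by selective hydrolysis of the labile silyl ester leaves the phenol protected, so that the acid can be coupled without self-esterification.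

Step 16
Reactants: 22 (R)-6-[(S)-(tert-butyldimethylsilyloxy){(1S,2S)-2-[(S)-2-hydroxypropanoyl]cyclopropyl}methyl]-5,6-dihydro-2H-pyran-2-one; 25 (E)-3-[4-(tert-butyldimethylsilyloxy)phenyl]acrylic acid
Product: 26 (S)-1-{(1S,2S)-2-[(S)-(tert-butyldimethylsilyloxy)((R)-6-oxo-3,6-dihydro-2H-pyran-2-yl)methyl]cyclopropyl}-1-oxopropan-2-yl (E)-3-[4-(tert-butyldimethylsilyloxy)phenyl]acrylate
Conditions: DCC, DMAP (cat.), CH2Cl2, 0 °C → rt
Reagents that add atoms: none
Why: Steglich esterification (carbodiimide activation and DMAP acyl transfer) of the unhindered C11 alcohol with retention at C11, run cold with little DMAP to limit epimerisation of the α-acyloxy ketone.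

Step 17
Reactants: 26 (S)-1-{(1S,2S)-2-[(S)-(tert-butyldimethylsilyloxy)((R)-6-oxo-3,6-dihydro-2H-pyran-2-yl)methyl]cyclopropyl}-1-oxopropan-2-yl (E)-3-[4-(tert-butyldimethylsilyloxy)phenyl]acrylate
Product: 27 brevipolide G
Conditions: HF·pyridine, THF, 0 °C → rt
Reagents that add atoms: none
Why: Fluoride cleavage of the alkyl and aryl Si–O bonds in an acidic, non-basic medium, in which the coumarate ester, the lactone, the C11 centre and the cyclopropyl carbinol should survive.

**Compound list**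

1 | ethyl (S)-lactate | C[C@H](O)C(=O)OCC | starting material
2 | (S)-2-hydroxy-N-methoxy-N-methylpropanamide | C[C@H](O)C(=O)N(C)OC | intermediate
3 | (S)-N-methoxy-N-methyl-2-(triethylsilyloxy)propanamide | C[C@H](O[Si](CC)(CC)CC)C(=O)N(C)OC | intermediate
4 | but-3-enylmagnesium bromide | C=CCC[Mg]Br | starting material
5 | (S)-2-(triethylsilyloxy)hept-6-en-3-one | C[C@H](O[Si](CC)(CC)CC)C(=O)CCC=C | intermediate
6 | (Z)-but-2-ene-1,4-diol | OC/C=C\CO | starting material
7 | (S,Z)-8-hydroxy-2-(triethylsilyloxy)oct-6-en-3-one | C[C@H](O[Si](CC)(CC)CC)C(=O)CC/C=C\CO | intermediate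
8 | (S)-5-[(2S,3R)-3-(hydroxymethyl)oxiran-2-yl]-2-(triethylsilyloxy)pentan-3-one (cis-epoxide) | C[C@H](O[Si](CC)(CC)CC)C(=O)CC[C@@H]1O[C@@H]1CO | intermediate
9 | (2S,3S)-3-[(S)-3-oxo-4-(triethylsilyloxy)pentyl]oxirane-2-carbaldehyde (cis-epoxide) | C[C@H](O[Si](CC)(CC)CC)C(=O)CC[C@@H]1O[C@@H]1C=O | intermediate
10 | allylmagnesium bromide | C=CC[Mg]Br | starting material
11 | (+)-B-allyldiisopinocampheylborane (isopinocampheyl groups from (−)-α-pinene) | C=CCB([C@H]1C[C@H]2C[C@@H]([C@@H]1C)C2(C)C)[C@H]1C[C@H]2C[C@@H]([C@@H]1C)C2(C)C | intermediate (not isolated)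
12 | O-diisopinocampheylboryl adduct (borinate ester of 13 at C5–O) | C[C@H](O[Si](CC)(CC)CC)C(=O)CC[C@@H]1O[C@@H]1[C@@H](CC=C)OB([C@H]1C[C@H]2C[C@@H]([C@@H]1C)C2(C)C)[C@H]1C[C@H]2C[C@@H]([C@@H]1C)C2(C)C | intermediate (not isolated)
13 | (S)-5-{(2S,3R)-3-[(R)-1-hydroxybut-3-en-1-yl]oxiran-2-yl}-2-(triethylsilyloxy)pentan-3-one | C[C@H](O[Si](CC)(CC)CC)C(=O)CC[C@@H]1O[C@@H]1[C@H](O)CC=C | intermediate
14 | (S)-5-{(2S,3S)-3-[(R)-1-(4-methoxybenzyloxy)but-3-en-1-yl]oxiran-2-yl}-2-(triethylsilyloxy)pentan-3-one | C[C@H](O[Si](CC)(CC)CC)C(=O)CC[C@@H]1O[C@@H]1[C@H](OCc1ccc(OC)cc1)CC=C | intermediate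
15 | lithium (Z)-enolate of 14 (C9=C10, O–Li) | C[C@H](O[Si](CC)(CC)CC)/C(O[Li])=C/C[C@@H]1O[C@@H]1[C@H](OCc1ccc(OC)cc1)CC=C | intermediate (not isolated)
16 | (S)-1-{(1S,2S)-2-[(1S,2R)-1-hydroxy-2-(4-methoxybenzyloxy)pent-4-en-1-yl]cyclopropyl}-2-(triethylsilyloxy)propan-1-one | C[C@H](O[Si](CC)(CC)CC)C(=O)[C@H]1C[C@@H]1[C@H](O)[C@H](OCc1ccc(OC)cc1)CC=C | intermediate
17 | (S)-1-{(1S,2S)-2-[(1S,2R)-1-(tert-butyldimethylsilyloxy)-2-(4-methoxybenzyloxy)pent-4-en-1-yl]cyclopropyl}-2-(triethylsilyloxy)propan-1-one | C[C@H](O[Si](CC)(CC)CC)C(=O)[C@H]1C[C@@H]1[C@H](O[Si](C)(C)C(C)(C)C)[C@H](OCc1ccc(OC)cc1)CC=C | intermediate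
18 | (S)-1-{(1S,2S)-2-[(1S,2R)-1-(tert-butyldimethylsilyloxy)-2-hydroxypent-4-en-1-yl]cyclopropyl}-2-(triethylsilyloxy)propan-1-one | C[C@H](O[Si](CC)(CC)CC)C(=O)[C@H]1C[C@@H]1[C@H](O[Si](C)(C)C(C)(C)C)[C@H](O)CC=C | intermediate
19 | acryloyl chloride | C=CC(=O)Cl | starting material
20 | (1S,2R)-1-(tert-butyldimethylsilyloxy)-1-{(1S,2S)-2-[(S)-2-(triethylsilyloxy)propanoyl]cyclopropyl}pent-4-en-2-yl acrylate | C[C@H](O[Si](CC)(CC)CC)C(=O)[C@H]1C[C@@H]1[C@H](O[Si](C)(C)C(C)(C)C)[C@H](OC(=O)C=C)CC=C | intermediate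
21 | (R)-6-[(S)-(tert-butyldimethylsilyloxy){(1S,2S)-2-[(S)-2-(triethylsilyloxy)propanoyl]cyclopropyl}methyl]-5,6-dihydro-2H-pyran-2-one | C[C@H](O[Si](CC)(CC)CC)C(=O)[C@H]1C[C@@H]1[C@H](O[Si](C)(C)C(C)(C)C)[C@H]1CC=CC(=O)O1 | intermediate
22 | (R)-6-[(S)-(tert-butyldimethylsilyloxy){(1S,2S)-2-[(S)-2-hydroxypropanoyl]cyclopropyl}methyl]-5,6-dihydro-2H-pyran-2-one | C[C@H](O)C(=O)[C@H]1C[C@@H]1[C@H](O[Si](C)(C)C(C)(C)C)[C@H]1CC=CC(=O)O1 | intermediate
23 | p-coumaric acid | OC(=O)/C=C/c1ccc(O)cc1 | starting material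
24 | tert-butyldimethylsilyl (E)-3-[4-(tert-butyldimethylsilyloxy)phenyl]acrylate | CC(C)(C)[Si](C)(C)OC(=O)/C=C/c1ccc(O[Si](C)(C)C(C)(C)C)cc1 | intermediate (not isolated)
25 | (E)-3-[4-(tert-butyldimethylsilyloxy)phenyl]acrylic acid | OC(=O)/C=C/c1ccc(O[Si](C)(C)C(C)(C)C)cc1 | intermediate
26 | (S)-1-{(1S,2S)-2-[(S)-(tert-butyldimethylsilyloxy)((R)-6-oxo-3,6-dihydro-2H-pyran-2-yl)methyl]cyclopropyl}-1-oxopropan-2-yl (E)-3-[4-(tert-butyldimethylsilyloxy)phenyl]acrylate | C[C@H](OC(=O)/C=C/c1ccc(O[Si](C)(C)C(C)(C)C)cc1)C(=O)[C@H]1C[C@@H]1[C@H](O[Si](C)(C)C(C)(C)C)[C@H]1CC=CC(=O)O1 | intermediate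
27 | brevipolide G (5R,6S,7S,9S,11S) | C[C@H](OC(=O)/C=C/c1ccc(O)cc1)C(=O)[C@H]1C[C@@H]1[C@H](O)[C@H]1CC=CC(=O)O1 | target

**Step count**

Total: 17 steps. Longest linear sequence: 16 steps (steps 1–14, 16 and 17 from ethyl (S)-lactate); step 15 is a one-step side branch.

**Steps most likely to fail**

1. Step 9 (cyclopropane closure). The lithium enolate may open the epoxide only slowly, so that proton transfer toward C11 (with epimerisation) or O-alkylation competes with C–C bond formation. The fallback sets out from 14 and comes back at 16, keeping the same C7–C9 bond but changing the nucleophile to a metalated hydrazone. Condensation of 14 with 1,1-dimethylhydrazine (EtOH, cat. AcOH, rt) would give the epoxy (E)-N,N-dimethylhydrazone F1. LiN(iPr)2 (THF, −78 → 0 °C) would metalate the less substituted α-carbon C9, and the aza-enolate, a stronger and purely carbon-centred nucleophile of a class known to open epoxides, would close onto C7 with inversion to give the cyclopropyl carbinol hydrazone F2. Mild hydrolysis (CuCl2, THF/pH 7 buffer) would return ketone 16.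

2. Step 4 (Z-selective cross-metathesis). The Z geometry may erode through secondary metathesis, 5 may homodimerise, or the catalyst may decompose early in the presence of the free diol. The fallback sets out from 3 and comes back at 7, making the cis alkene by alkyne semi-hydrogenation instead. The lithium acetylide of 4-methoxybenzyl propargyl ether (n-BuLi, THF, −78 °C) would open oxirane with BF3·OEt2 to give 5-(4-methoxybenzyloxy)pent-3-yn-1-ol F3. CBr4/PPh3 (CH2Cl2, 0 °C) would give 1-{[(5-bromopent-2-yn-1-yl)oxy]methyl}-4-methoxybenzene F4. Its Grignard reagent (Mg, THF) would acylate Weinreb amide 3 to give (S)-8-(4-methoxybenzyloxy)-2-(triethylsilyloxy)oct-6-yn-3-one F5. Hydrogenation over Pd/CaCO3 poisoned with Pb(OAc)2 and quinoline (H2, EtOAc) would give (S,Z)-8-(4-methoxybenzyloxy)-2-(triethylsilyloxy)oct-6-en-3-one F6, and DDQ (CH2Cl2/pH 7 buffer) would free allylic alcohol 7.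

3. Step 8 (PMB protection of the epoxy keto alcohol). Transfer to the hindered C5 hydroxyl may be slow, and the cationic benzylating agent may instead trigger attack of the ketone oxygen or the hydroxyl on the epoxide. The fallback sets out from 13 and comes back at 18, using an acetal-type group that is put on with an amine base only and also comes off with DDQ. 2-[(Chloromethoxy)methyl]naphthalene and iPr2NEt (CH2Cl2, rt) would give the C5 (2-naphthylmethoxy)methyl ether F7. LiN(SiMe3)2 (THF, −78 → 0 °C) would close the cyclopropane as in step 9 to give the cyclopropyl carbinol F8. TBSOTf/2,6-lutidine (CH2Cl2, −78 °C) would give the C6 TBS ether F9, and DDQ (CH2Cl2/pH 7 buffer) would remove the acetal group to give 18.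

**Further compounds**

F1 | step 9 | (E)-N,N-dimethylhydrazone of epoxy ketone 14 | C[C@H](O[Si](CC)(CC)CC)/C(=N/N(C)C)CC[C@@H]1O[C@@H]1[C@H](OCc1ccc(OC)cc1)CC=C
F2 | step 9 | (E)-N,N-dimethylhydrazone of cyclopropyl ketone 16 | C[C@H](O[Si](CC)(CC)CC)/C(=N/N(C)C)[C@H]1C[C@@H]1[C@H](O)[C@H](OCc1ccc(OC)cc1)CC=C
F3 | step 4 | 5-(4-methoxybenzyloxy)pent-3-yn-1-ol | COc1ccc(COCC#CCCO)cc1
F4 | step 4 | 1-{[(5-bromopent-2-yn-1-yl)oxy]methyl}-4-methoxybenzene | COc1ccc(COCC#CCCBr)cc1
F5 | step 4 | (S)-8-(4-methoxybenzyloxy)-2-(triethylsilyloxy)oct-6-yn-3-one | C[C@H](O[Si](CC)(CC)CC)C(=O)CCC#CCOCc1ccc(OC)cc1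
F6 | step 4 | (S,Z)-8-(4-methoxybenzyloxy)-2-(triethylsilyloxy)oct-6-en-3-one | C[C@H](O[Si](CC)(CC)CC)C(=O)CC/C=C\COCc1ccc(OC)cc1
F7 | step 8 | (S)-5-{(2S,3S)-3-[(R)-1-[(2-naphthylmethoxy)methoxy]but-3-en-1-yl]oxiran-2-yl}-2-(triethylsilyloxy)pentan-3-one | C[C@H](O[Si](CC)(CC)CC)C(=O)CC[C@@H]1O[C@@H]1[C@H](OCOCc1ccc2ccccc2c1)CC=C
F8 | step 8 | (S)-1-{(1S,2S)-2-[(1S,2R)-1-hydroxy-2-[(2-naphthylmethoxy)methoxy]pent-4-en-1-yl]cyclopropyl}-2-(triethylsilyloxy)propan-1-one | C[C@H](O[Si](CC)(CC)CC)C(=O)[C@H]1C[C@@H]1[C@H](O)[C@H](OCOCc1ccc2ccccc2c1)CC=C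
F9 | step 8 | (S)-1-{(1S,2S)-2-[(1S,2R)-1-(tert-butyldimethylsilyloxy)-2-[(2-naphthylmethoxy)methoxy]pent-4-en-1-yl]cyclopropyl}-2-(triethylsilyloxy)propan-1-one | C[C@H](O[Si](CC)(CC)CC)C(=O)[C@H]1C[C@@H]1[C@H](O[Si](C)(C)C(C)(C)C)[C@H](OCOCc1ccc2ccccc2c1)CC=C
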